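**Retrosynthetic overview**

- The 1,2-dioxane is opened at O–C16 (6-exo conjugate addition of a C13 tertiary hydroperoxide to a C16=C17 2-methyl enoate, as in the presumed biogenesis, here run under a chiral Brønsted base) and at C13–O (Markovnikov radical oxygenation of a 1,1-disubstituted alkene with O2).
- The side chain is cut at C16=C17 (cross-metathesis with methyl methacrylate) and at C12–C13 (copper-catalysed coupling of a C12 iodide with a hexa-1,5-dien-2-yl Grignard reagent).
- The 9α-hydroxy-8α-methyl decalin comes from trans-diaxial hydride opening of the 8α,9α-epoxide of the tetrasubstituted alkene made from (+)-sclareolide.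
- Ring order: rings A and B are taken intact from sclareolide (C5, C10); the dioxane is the only ring formed, in the penultimate step.

Assumption: labdane-type numbering is used (decalin C1–C10, side chain C11–C17, carboxyl C18; dioxane = O–O–C16–C15–C14–C13), and the C13 epimer pair that radical oxygenation gives is parted after ring closure.

**Route**

Step 1
Reactants: 1 (+)-sclareolide
Product: 2 methyl 2-[(4aS,8aS)-2,5,5,8a-tetramethyl-3,4,4a,5,6,7,8,8a-octahydronaphthalen-1-yl]acetate
Conditions: H2SO4 (conc.), MeOH, reflux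
Reagents that add atoms: methanol, CO
Why: Acid-catalysed methanolysis of the lactone with E1 loss of the tertiary C8 oxygen and acid equilibration of the alkene isomers gives mainly the thermodynamically favoured tetrasubstituted 8(9)-alkene (the minor 7-ene ester is separated and recycled under the same acid), C5 and C10 being carried over unchanged from 1.

Step 2
Reactants: 2 (8(9)-ene methyl ester)
Product: 3 methyl 2-[(1S,2R,4aS,8aS)-1,2-epoxy-2,5,5,8a-tetramethyldecahydronaphthalen-1-yl]acetate
Conditions: mCPBA, CH2Cl2/aq. NaHCO3 (two-phase buffer), 0 °C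
Reagents that add atoms: 3-chloroperoxybenzoic acid, OOC(=O)c1cccc(Cl)c1
Why: Prilezhaev epoxidation takes place on the α face, anti to the axial C10 methyl group, so the epoxide oxygen (the future C9 hydroxyl) is set as 9α, while the buffer keeps the ester carbonyl from opening the epoxide.

Step 3
Reactants: 3 (8α,9α-epoxy ester)
Product: 4 (1R,2R,4aS,8aS)-1-(2-hydroxyethyl)-2,5,5,8a-tetramethyldecahydronaphthalen-1-ol
Conditions: LiEt3BH (6 equiv), THF, 0 °C to reflux; then H2O
Reagents that add atoms: none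
Why: Lithium triethylborohydride reduces the ester to the primary alcohol and opens the tetrasubstituted epoxide by SN2 attack at the less encumbered C8 from the β face (trans-diaxial, Fürst–Plattner opening), which inverts C8 to 8β-H/8α-methyl and leaves the C9–O bond as the axial 9α-hydroxyl.

Step 4
Reactants: 4 (9α,12-diol)
Product: 5 (1R,2R,4aS,8aS)-1-(2-iodoethyl)-2,5,5,8a-tetramethyldecahydronaphthalen-1-ol
Conditions: I2, PPh3, imidazole, CH2Cl2, 0 °C to rt
Reagents that add atoms: iodine, II
Why: Appel-type (Garegg–Samuelsson) iodination converts only the primary alcohol through its alkoxyphosphonium salt, the hindered tertiary C9 hydroxyl being inert, and no stereocentre is touched.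

Step 5
Reactants: 6 2,3-dibromoprop-1-ene; 7 allylmagnesium bromide
Product: 8 2-bromohexa-1,5-diene
Conditions: Et2O, 0 °C to rt
Reagents that add atoms: none
Why: The allyl Grignard reagent displaces the allylic bromide (SN2 or SN2', both give the same product) while the vinylic C–Br bond does not react.

Step 6
Reactants: 5 (iodo alcohol); 8 2-bromohexa-1,5-diene
Product: 10 (1R,2R,4aS,8aS)-2,5,5,8a-tetramethyl-1-(3-methylidenehept-6-en-1-yl)decahydronaphthalen-1-ol, via hexa-1,5-dien-2-ylmagnesium bromide 9 (not isolated)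
Conditions: 8, Mg, THF, 50 °C; then 5, CuI (10 mol%), THF, −30 to 0 °C (3 equiv of 9)
Reagents that add atoms: none
Why: Copper-catalysed Kochi-type cross-coupling joins the alkenyl Grignard reagent to the primary iodide (C12–C13 bond) after the first equivalent has turned the tertiary alcohol into its alkoxide (ROMgBr), the low temperature keeping this 3-iodo alkoxide from oxetane closure or Grob fragmentation; no stereocentre is touched.

Step 7
Reactants: 10 (diene alcohol); 11 methyl methacrylate
Product: 12 methyl (2E)-8-[(1R,2R,4aS,8aS)-1-hydroxy-2,5,5,8a-tetramethyldecahydronaphthalen-1-yl]-2-methyl-6-methylideneoct-2-enoate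
Conditions: 11 (10 equiv), second-generation Hoveyda–Grubbs catalyst RuCl2(=CH-C6H4-2-OiPr)(H2IMes) (5 mol%), CH2Cl2, 40 °C
Reagents that add atoms: none
Why: Olefin cross-metathesis of the monosubstituted alkene with excess methacrylate gives the trisubstituted enoate as the thermodynamically preferred (E)-isomer, the 1,1-disubstituted C13 alkene being too hindered to enter the cycle and ring closure being impossible (it would need a cyclobutene).

Step 8
Reactants: 12 (dienoate)
Product: 13 methyl (2E,6RS)-8-[(1R,2R,4aS,8aS)-1-hydroxy-2,5,5,8a-tetramethyldecahydronaphthalen-1-yl]-2,6-dimethyl-6-[(triethylsilyl)peroxy]oct-2-enoate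
Conditions: Co(thd)2 (10 mol%; thd = 2,2,6,6-tetramethylheptane-3,5-dionate), O2 (1 atm), Et3SiH (3 equiv), ClCH2CH2Cl, rt
Reagents that add atoms: dioxygen, O=O; triethylsilane, CC[SiH](CC)CC
Why: Mukaiyama–Isayama hydroperoxysilylation: hydrogen-atom transfer from the Co–H species formed from Co(thd)2 and Et3SiH to the electron-rich 1,1-disubstituted alkene gives the tertiary C13 radical, which is trapped by O2 and silylated, whereas the electron-poor enoate and the tertiary alcohol are untouched; the radical lies four bonds from the nearest stereocentre, so C13 is formed as a ca. 1:1 epimer pair of which the 13S (6S in the name) epimer is the productive one.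

Step 9
Reactants: 13 (silyl peroxide, both C13 epimers)
Product: 15 methyl (2S)-2-[(3S,6S)-6-{2-[(1R,2R,4aS,8aS)-1-hydroxy-2,5,5,8a-tetramethyldecahydronaphthalen-1-yl]ethyl}-6-methyl-1,2-dioxan-3-yl]propanoate, via tertiary hydroperoxide 14 (not isolated)
Conditions: HCl (cat.), MeOH, 0 °C, then evaporation from toluene; chiral bifunctional iminophosphorane–thiourea base ArNHC(S)NH–CH(t-Bu)–CH2–N=P(4-MeOC6H4)3, Ar = 3,5-(CF3)2C6H3 (10 mol%), toluene, −20 °C; chromatography
Reagents that add atoms: none
Why: Proposed new method: acid methanolysis frees the tertiary hydroperoxide, which the superbasic iminophosphorane deprotonates while the thiourea arm binds the ester carbonyl, so the ion-paired peroxide anion adds 6-exo-trig to one face of the enoate through a chair with the C16 side chain equatorial (catalyst control sets C16 as S; the catalyst antipode that gives this sense is chosen by screening), and the ester enolate is then protonated by the aminophosphonium on the face syn to the ring oxygen in its A(1,3)-minimised rotamer (sets C17 as S, the 16,17-anti relationship); the 13S hydroperoxide therefore gives 15 (C3 and C6 chains trans-diequatorial) and the 13R hydroperoxide a 3,6-cis dioxane that, with any C17 epimer, is removed by chromatography; the closest known reaction types are the amine-promoted intramolecular peroxy-Michael addition of hydroperoxides to enoates and the iminophosphorane-catalysed enantioselective intramolecular oxa-Michael addition of alcohols to α,β-unsaturated esters.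

Step 10
Reactants: 15 (dioxane methyl ester)
Product: 16 (2S)-2-[(3S,6S)-6-{2-[(1R,2R,4aS,8aS)-1-hydroxy-2,5,5,8a-tetramethyldecahydronaphthalen-1-yl]ethyl}-6-methyl-1,2-dioxan-3-yl]propanoic acid
Conditions: LiOH, THF/H2O (3:1), 0 °C to rt; then dilute HCl to pH 3
Reagents that add atoms: lithium hydroxide, [Li+].[OH-]
Why: Saponification of the methyl ester at low temperature is faster than enolisation, so C17 is not epimerised and no retro-Michael opening occurs, and the dialkyl peroxide is stable to hydroxide and to the mild acidification.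

**Compound list**

1 | (+)-sclareolide, (3aR,5aS,9aS,9bR)-3a,6,6,9a-tetramethyldecahydronaphtho[2,1-b]furan-2(1H)-one | O=C1C[C@H]2[C@](C)(O1)CC[C@H]3C(C)(C)CCC[C@@]32C | starting material
2 | methyl 2-[(4aS,8aS)-2,5,5,8a-tetramethyl-3,4,4a,5,6,7,8,8a-octahydronaphthalen-1-yl]acetate | COC(=O)CC1=C(C)CC[C@H]3C(C)(C)CCC[C@@]31C | intermediate
3 | methyl 2-[(1S,2R,4aS,8aS)-1,2-epoxy-2,5,5,8a-tetramethyldecahydronaphthalen-1-yl]acetate (8α,9α-epoxide) | COC(=O)C[C@]14O[C@]4(C)CC[C@H]3C(C)(C)CCC[C@@]31C | intermediate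
4 | (1R,2R,4aS,8aS)-1-(2-hydroxyethyl)-2,5,5,8a-tetramethyldecahydronaphthalen-1-ol | OCC[C@@]2(O)[C@H](C)CC[C@H]3C(C)(C)CCC[C@@]32C | intermediate
5 | (1R,2R,4aS,8aS)-1-(2-iodoethyl)-2,5,5,8a-tetramethyldecahydronaphthalen-1-ol | ICC[C@@]2(O)[C@H](C)CC[C@H]3C(C)(C)CCC[C@@]32C | intermediate
6 | 2,3-dibromoprop-1-ene | C=C(Br)CBr | starting material
7 | allylmagnesium bromide | C=CC[Mg]Br | starting material
8 | 2-bromohexa-1,5-diene | C=CCCC(Br)=C | intermediate
9 | hexa-1,5-dien-2-ylmagnesium bromide | C=CCCC(=C)[Mg]Br | intermediate (not isolated)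
10 | (1R,2R,4aS,8aS)-2,5,5,8a-tetramethyl-1-(3-methylidenehept-6-en-1-yl)decahydronaphthalen-1-ol | C=CCCC(=C)CC[C@@]2(O)[C@H](C)CC[C@H]3C(C)(C)CCC[C@@]32C | intermediate
11 | methyl methacrylate | C=C(C)C(=O)OC | starting material
12 | methyl (2E)-8-[(1R,2R,4aS,8aS)-1-hydroxy-2,5,5,8a-tetramethyldecahydronaphthalen-1-yl]-2-methyl-6-methylideneoct-2-enoate | COC(=O)/C(C)=C/CCC(=C)CC[C@@]2(O)[C@H](C)CC[C@H]3C(C)(C)CCC[C@@]32C | intermediate
13 | methyl (2E,6RS)-8-[(1R,2R,4aS,8aS)-1-hydroxy-2,5,5,8a-tetramethyldecahydronaphthalen-1-yl]-2,6-dimethyl-6-[(triethylsilyl)peroxy]oct-2-enoate (both C13 epimers; C13 left undefined) | COC(=O)/C(C)=C/CCC(C)(OO[Si](CC)(CC)CC)CC[C@@]2(O)[C@H](C)CC[C@H]3C(C)(C)CCC[C@@]32C | intermediate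
14 | methyl (2E,6RS)-6-hydroperoxy-8-[(1R,2R,4aS,8aS)-1-hydroxy-2,5,5,8a-tetramethyldecahydronaphthalen-1-yl]-2,6-dimethyloct-2-enoate (both C13 epimers; C13 left undefined) | COC(=O)/C(C)=C/CCC(C)(OO)CC[C@@]2(O)[C@H](C)CC[C@H]3C(C)(C)CCC[C@@]32C | intermediate (not isolated)
15 | methyl (2S)-2-[(3S,6S)-6-{2-[(1R,2R,4aS,8aS)-1-hydroxy-2,5,5,8a-tetramethyldecahydronaphthalen-1-yl]ethyl}-6-methyl-1,2-dioxan-3-yl]propanoate | C[C@H](C(=O)OC)[C@@H]1CC[C@@](C)(CC[C@@]2(O)[C@H](C)CC[C@H]3C(C)(C)CCC[C@@]32C)OO1 | intermediate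
16 | (2S)-2-[(3S,6S)-6-{2-[(1R,2R,4aS,8aS)-1-hydroxy-2,5,5,8a-tetramethyldecahydronaphthalen-1-yl]ethyl}-6-methyl-1,2-dioxan-3-yl]propanoic acid (CNP0328037.1) | C[C@H](C(=O)O)[C@@H]1CC[C@@](C)(CC[C@@]2(O)[C@H](C)CC[C@H]3C(C)(C)CCC[C@@]32C)OO1 | target

**Step count and risks**

Total step count: 10. Longest linear sequence: 9 (steps 1–4 and 6–10; step 5 makes the side-chain bromide).

Most likely to fail, first: step 9. The iminophosphorane may be consumed by the hydroperoxide, the 2-methyl enoate may be too poor an acceptor, and facial control may be low. The same step must also part the C13 epimer pair from step 8. The fallback changes the activation mode from Brønsted-base catalysis of an ester to covalent iminium catalysis of an enal. It sets out from 13. i-Bu2AlH (CH2Cl2, −78 °C) reduces the ester to the allylic alcohol (2E,6RS)-8-[(1R,2R,4aS,8aS)-1-hydroxy-2,5,5,8a-tetramethyldecahydronaphthalen-1-yl]-2,6-dimethyl-6-[(triethylsilyl)peroxy]oct-2-en-1-ol F7. MnO2 (CH2Cl2, rt) oxidises it to (2E,6RS)-8-[(1R,2R,4aS,8aS)-1-hydroxy-2,5,5,8a-tetramethyldecahydronaphthalen-1-yl]-2,6-dimethyl-6-[(triethylsilyl)peroxy]oct-2-enal F8. HCl in MeOH frees (2E,6RS)-6-hydroperoxy-8-[(1R,2R,4aS,8aS)-1-hydroxy-2,5,5,8a-tetramethyldecahydronaphthalen-1-yl]-2,6-dimethyloct-2-enal F9, which is not isolated. The bis(trifluoroacetate) of 9-amino-9-deoxy-epi-quinine (20 mol%, toluene, 0 °C) forms the iminium ion, the hydroperoxide adds to its β-carbon and the enamine is protonated; this elementary step is known from amine-catalysed hydroperoxide additions to α-branched enals. The product is (2S)-2-[(3S,6S)-6-{2-[(1R,2R,4aS,8aS)-1-hydroxy-2,5,5,8a-tetramethyldecahydronaphthalen-1-yl]ethyl}-6-methyl-1,2-dioxan-3-yl]propanal F10. Buffered chlorite (NaClO2, NaH2PO4, 2-methylbut-2-ene, t-BuOH/H2O) oxidises it at once to 16, where the branch rejoins the route.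

Second: step 3. Hydride attack on a tetrasubstituted epoxide is slow, and the C12 alkoxide formed first could open the epoxide itself to a tetrahydrofuran. The fallback replaces nucleophilic opening by isomerisation and radical hydrogenation. It sets out from 3. LiAlH4 (Et2O, −20 °C) reduces only the ester and gives 2-[(1S,2R,4aS,8aS)-1,2-epoxy-2,5,5,8a-tetramethyldecahydronaphthalen-1-yl]ethanol F1. Diethylaluminium 2,2,6,6-tetramethylpiperidide (toluene, 0 °C) removes a proton from the C8 methyl group and gives the exocyclic allylic alcohol (1R,4aS,8aS)-1-(2-hydroxyethyl)-5,5,8a-trimethyl-2-methylidenedecahydronaphthalen-1-ol F2, with the C9–O bond untouched. Hydrogen-atom-transfer hydrogenation (Mn(dpm)3 with dpm = 2,2,6,6-tetramethylheptane-3,5-dionate, PhSiH3, t-BuOOH, i-PrOH, rt) then reduces the alkene through the tertiary C8 radical so that the methyl group ends equatorial (8α; the axial alternative would be 1,3-diaxial to the C10 methyl). This is diol 4, where the branch rejoins the route.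

Third: step 6. The 3-iodo alkoxide may close to an oxetane or fragment before it couples. The fallback changes the order of events so that the coupling is done before any oxygen is placed at C9, at the cost of one step. It sets out from 2. LiAlH4 (THF, 0 °C) gives 2-[(4aS,8aS)-2,5,5,8a-tetramethyl-3,4,4a,5,6,7,8,8a-octahydronaphthalen-1-yl]ethanol F3. I2, PPh3 and imidazole give (4aS,8aS)-1-(2-iodoethyl)-2,5,5,8a-tetramethyl-3,4,4a,5,6,7,8,8a-octahydronaphthalene F4. CuI-catalysed coupling with 9 gives (4aS,8aS)-2,5,5,8a-tetramethyl-1-(3-methylidenehept-6-en-1-yl)-3,4,4a,5,6,7,8,8a-octahydronaphthalene F5. mCPBA (1.0 equiv, CH2Cl2, −20 °C) epoxidises only the tetrasubstituted ring alkene, from the α face, to give (1S,2R,4aS,8aS)-1,2-epoxy-2,5,5,8a-tetramethyl-1-(3-methylidenehept-6-en-1-yl)decahydronaphthalene F6. LiEt3BH (THF, reflux) opens the epoxide as in step 3 and gives 10, where the branch rejoins the route.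

**Further compounds**

F1 | step 3 | 2-[(1S,2R,4aS,8aS)-1,2-epoxy-2,5,5,8a-tetramethyldecahydronaphthalen-1-yl]ethanol | OCC[C@]14O[C@]4(C)CC[C@H]3C(C)(C)CCC[C@@]31C
F2 | step 3 | (1R,4aS,8aS)-1-(2-hydroxyethyl)-5,5,8a-trimethyl-2-methylidenedecahydronaphthalen-1-ol | OCC[C@@]2(O)C(=C)CC[C@H]3C(C)(C)CCC[C@@]32C
F3 | step 6 | 2-[(4aS,8aS)-2,5,5,8a-tetramethyl-3,4,4a,5,6,7,8,8a-octahydronaphthalen-1-yl]ethanol | OCCC1=C(C)CC[C@H]3C(C)(C)CCC[C@@]31C
F4 | step 6 | (4aS,8aS)-1-(2-iodoethyl)-2,5,5,8a-tetramethyl-3,4,4a,5,6,7,8,8a-octahydronaphthalene | ICCC1=C(C)CC[C@H]3C(C)(C)CCC[C@@]31C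
F5 | step 6 | (4aS,8aS)-2,5,5,8a-tetramethyl-1-(3-methylidenehept-6-en-1-yl)-3,4,4a,5,6,7,8,8a-octahydronaphthalene | C=CCCC(=C)CCC1=C(C)CC[C@H]3C(C)(C)CCC[C@@]31C
F6 | step 6 | (1S,2R,4aS,8aS)-1,2-epoxy-2,5,5,8a-tetramethyl-1-(3-methylidenehept-6-en-1-yl)decahydronaphthalene | C=CCCC(=C)CC[C@]14O[C@]4(C)CC[C@H]3C(C)(C)CCC[C@@]31C
F7 | step 9 | (2E,6RS)-8-[(1R,2R,4aS,8aS)-1-hydroxy-2,5,5,8a-tetramethyldecahydronaphthalen-1-yl]-2,6-dimethyl-6-[(triethylsilyl)peroxy]oct-2-en-1-ol | OC/C(C)=C/CCC(C)(OO[Si](CC)(CC)CC)CC[C@@]2(O)[C@H](C)CC[C@H]3C(C)(C)CCC[C@@]32C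
F8 | step 9 | (2E,6RS)-8-[(1R,2R,4aS,8aS)-1-hydroxy-2,5,5,8a-tetramethyldecahydronaphthalen-1-yl]-2,6-dimethyl-6-[(triethylsilyl)peroxy]oct-2-enal | O=C/C(C)=C/CCC(C)(OO[Si](CC)(CC)CC)CC[C@@]2(O)[C@H](C)CC[C@H]3C(C)(C)CCC[C@@]32C
F9 | step 9 | (2E,6RS)-6-hydroperoxy-8-[(1R,2R,4aS,8aS)-1-hydroxy-2,5,5,8a-tetramethyldecahydronaphthalen-1-yl]-2,6-dimethyloct-2-enal | O=C/C(C)=C/CCC(C)(OO)CC[C@@]2(O)[C@H](C)CC[C@H]3C(C)(C)CCC[C@@]32C
F10 | step 9 | (2S)-2-[(3S,6S)-6-{2-[(1R,2R,4aS,8aS)-1-hydroxy-2,5,5,8a-tetramethyldecahydronaphthalen-1-yl]ethyl}-6-methyl-1,2-dioxan-3-yl]propanal | C[C@H](C=O)[C@@H]1CC[C@@](C)(CC[C@@]2(O)[C@H](C)CC[C@H]3C(C)(C)CCC[C@@]32C)OO1
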